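**Strategy.** The target is the 2,4-trans-flavan-4-ol (2S,4R). Everything rests on closing ring C at the C4–C4a bond: (S)-3-aryloxy-3-arylpropanal 15, which already carries O1–C2 and the C2 stereocentre (from an iridium-catalysed asymmetric allylic etherification), undergoes an Me2AlCl-mediated intramolecular Friedel–Crafts hydroxyalkylation. The step exploits C4a of ring A, the only free carbon ortho to O1, para to the C7 methoxy group and flanked by two oxygens: in one operation it closes the pyran ring, delivers C4 at the alcohol oxidation level and sets the C4 stereocentre, the pseudo-equatorial C2 aryl group and the peri C5 silyloxy group steering the C4–O bond pseudo-axial.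

Key step: step 8

Assumption: the (Sa,Sc,Sc) phosphoramidite is taken to give the (S)-ether in step 5, by analogy with the usual sense of induction of this catalyst family with cinnamyl carbonates; should the sense be opposite, the enantiomeric ligand is used.

Step 1
Reactants: 1 3,5-dimethoxyphenol
Product: 2 (3,5-dimethoxyphenoxy)triisopropylsilane
Conditions: TIPSCl, imidazole, DMF, 0 °C to rt
Reagents that add atoms: triisopropylsilyl chloride, CC(C)[Si](Cl)(C(C)C)C(C)C
Why: Imidazole-promoted silylation of a phenol; the bulky, non-coordinating OSi(iPr)3 group later shields its two neighbouring positions against lithiation and serves as the peri control element in step 8.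

Step 2
Reactants: 2 (3,5-dimethoxyphenoxy)triisopropylsilane; 3 1-bromo-3-methylbut-2-ene (prenyl bromide)
Product: 5 [3,5-dimethoxy-4-(3-methylbut-2-en-1-yl)phenoxy]triisopropylsilane, via aryllithium 4 (not isolated)
Conditions: n-BuLi, TMEDA, THF, 0 °C to rt; then CuBr·SMe2 (10 mol %), 3, −78 °C to rt
Reagents that add atoms: n-butyllithium, [Li]CCCC (its lithium stays in 4 only)
Why: Directed ortho-metalation at the carbon between the two methoxy groups (the most acidic site), followed by copper-catalysed SN2 allylation of the aryllithium with prenyl bromide.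

Step 3
Reactants: 5 [3,5-dimethoxy-4-(3-methylbut-2-en-1-yl)phenoxy]triisopropylsilane
Product: 7 3-methoxy-2-(3-methylbut-2-en-1-yl)-5-(triisopropylsilyloxy)phenol, via lithium aryloxide 6 (not isolated)
Conditions: LiPPh2 (1.5 equiv), THF, rt; then 1 M HCl
Reagents that add atoms: lithium diphenylphosphide, [Li]P(c1ccccc1)c1ccccc1 (its lithium stays in 6 only)
Why: Nucleophilic SN2 demethylation of an aryl methyl ether by diphenylphosphide should stop after one cleavage because the phenoxide formed deactivates the ring; the two methoxy groups are equivalent, so one phenol results, and the hindered aryl silyl ether and the alkene are expected to survive at room temperature.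

Step 4
Reactants: 8 tert-butyldimethyl(4-vinylphenoxy)silane; 9 allyl methyl carbonate
Product: 10 (E)-3-[4-(tert-butyldimethylsilyloxy)phenyl]prop-2-en-1-yl methyl carbonate
Conditions: second-generation Hoveyda–Grubbs catalyst RuCl2(H2IMes)(=CH-C6H4-2-OiPr) (3 mol %), 9 (3 equiv), CH2Cl2, 40 °C
Reagents that add atoms: none
Why: Olefin cross-metathesis of a styrene with an allylic carbonate, driven by loss of ethylene, should give the (E)-cinnamyl carbonate.

Step 5
Reactants: 7 3-methoxy-2-(3-methylbut-2-en-1-yl)-5-(triisopropylsilyloxy)phenol; 10 (E)-3-[4-(tert-butyldimethylsilyloxy)phenyl]prop-2-en-1-yl methyl carbonate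
Product: 12 (S)-tert-butyl(4-{1-[3-methoxy-2-(3-methylbut-2-en-1-yl)-5-(triisopropylsilyloxy)phenoxy]prop-2-en-1-yl}phenoxy)dimethylsilane, via sodium aryloxide 11 (not isolated)
Conditions: NaH (1.0 equiv), THF, 0 °C to rt; then 10, [Ir(cod)Cl]2 (2 mol %), (Sa,Sc,Sc)-O,O'-(1,1'-binaphthalene-2,2'-diyl) N,N-bis(1-phenylethyl)phosphoramidite (4 mol %, catalyst pre-activated with n-PrNH2), THF, rt to 50 °C
Reagents that add atoms: sodium hydride, [Na+].[H-] (its sodium stays in 11 only)
Why: Iridium-catalysed asymmetric allylic etherification of a linear cinnamyl carbonate with an alkali-metal aryloxide gives the branched allyl aryl ether; the sodium salt, made from the isolated phenol with NaH, is chosen as the more nucleophilic partner for this hindered ortho-substituted aryloxide, and the new C2 stereocentre is set by the phosphoramidite ligand, the (Sa,Sc,Sc) enantiomer being the one expected to give (S).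

Step 6
Reactants: 12 (S)-tert-butyl(4-{1-[3-methoxy-2-(3-methylbut-2-en-1-yl)-5-(triisopropylsilyloxy)phenoxy]prop-2-en-1-yl}phenoxy)dimethylsilane
Product: 14 (3S)-3-[4-(tert-butyldimethylsilyloxy)phenyl]-3-[3-methoxy-2-(3-methylbut-2-en-1-yl)-5-(triisopropylsilyloxy)phenoxy]propan-1-ol, via alkylborane 13 (not isolated)
Conditions: 9-BBN (1.5 equiv), THF, 0 °C to rt; then NaBO3·4H2O, H2O, rt
Reagents that add atoms: 9-borabicyclo[3.3.1]nonane, [H]B1C2CCCC1CCC2 (boron in 13 only); sodium perborate, [Na+].[Na+].O[B-]1(O)OO[B-](O)(O)OO1 (oxygen of the new hydroxyl group)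
Why: Hydroboration–oxidation; 9-BBN adds anti-Markovnikov to the monosubstituted alkene far faster than to the trisubstituted prenyl alkene, and perborate oxidises the C–B bond under mild conditions that should spare the aryl silyl ethers; C2 is not touched.

Step 7
Reactants: 14 (3S)-3-[4-(tert-butyldimethylsilyloxy)phenyl]-3-[3-methoxy-2-(3-methylbut-2-en-1-yl)-5-(triisopropylsilyloxy)phenoxy]propan-1-ol
Product: 15 (3S)-3-[4-(tert-butyldimethylsilyloxy)phenyl]-3-[3-methoxy-2-(3-methylbut-2-en-1-yl)-5-(triisopropylsilyloxy)phenoxy]propanal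
Conditions: Dess–Martin periodinane, NaHCO3, CH2Cl2, 0 °C to rt; used crude
Reagents that add atoms: none
Why: Dess–Martin oxidation of the primary alcohol under buffered, non-basic conditions, which avoids β-elimination of the aryloxide from the β-aryloxy aldehyde.

Step 8
Reactants: 15 (3S)-3-[4-(tert-butyldimethylsilyloxy)phenyl]-3-[3-methoxy-2-(3-methylbut-2-en-1-yl)-5-(triisopropylsilyloxy)phenoxy]propanal
Product: 17 (2S,4R)-2-[4-(tert-butyldimethylsilyloxy)phenyl]-7-methoxy-8-(3-methylbut-2-en-1-yl)-5-(triisopropylsilyloxy)chroman-4-ol, via aluminium alkoxide 16 (not isolated)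
Conditions: Me2AlCl (2.0 equiv), CH2Cl2 (0.01 M), −78 °C; quenched cold with aqueous KNaC4H4O6 (Rochelle salt)
Reagents that add atoms: dimethylaluminium chloride, C[Al](C)Cl (aluminium, one methyl and chloride in 16 only)
Why: Me2AlCl binds the aldehyde oxygen and C4a of ring A attacks the activated carbonyl carbon C4; the arenium ion then loses its proton to an Al–CH3 bond (methane), so the product is held as the chloro(methyl)aluminium alkoxide 16 and no Brønsted acid is left to ionise or dehydrate the benzylic C4–O bond. The closest known reaction type is the Lewis-acid-mediated intramolecular Friedel–Crafts hydroxyalkylation of electron-rich arenes by tethered aldehydes, the arene counterpart of the Me2AlCl carbonyl-ene cyclisation. Ring C closes in a 6-exo-trig mode at the carbonyl carbon (6-(enolendo)-exo-trig if the arene is counted as the enol-type partner). The new C4 stereocentre is controlled by the C2 stereocentre together with the C5 substituent: in the chair-like transition state the C2 aryl group is pseudo-equatorial and the aluminium-bound oxygen is expected to take the pseudo-axial position, because a pseudo-equatorial C4–O–Al unit would lie in the plane of ring A against the peri OSi(iPr)3 group, which gives the 2,4-trans isomer (4R). The step needs regioselectivity for C4a over C6 and chemoselectivity over the prenyl alkene: the three-atom tether from O1 can only reach C4a (C8 carries the prenyl group, C6 is out of reach), and attack by the trioxygenated arene through a six-membered transition state should be much faster than an ene reaction of the remote prenyl group.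

Step 9
Reactants: 17 (2S,4R)-2-[4-(tert-butyldimethylsilyloxy)phenyl]-7-methoxy-8-(3-methylbut-2-en-1-yl)-5-(triisopropylsilyloxy)chroman-4-ol
Product: 18 (2S,4R)-2-(4-hydroxyphenyl)-7-methoxy-8-(3-methylbut-2-en-1-yl)chromane-4,5-diol (4,5,4'-trihydroxy-7-methoxy-8-prenylflavan)
Conditions: TBAF, AcOH (1:1, 2.5 equiv), THF, 0 °C
Reagents that add atoms: none
Why: Fluoride-mediated cleavage of both aryl silyl ethers, buffered with acetic acid so that the acid- and base-labile benzylic C4 alcohol should be neither ionised nor eliminated; no stereocentre is touched.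

**Compound list**

1 | 3,5-dimethoxyphenol | COc1cc(O)cc(OC)c1 | starting material
2 | (3,5-dimethoxyphenoxy)triisopropylsilane | COc1cc(OC)cc(O[Si](C(C)C)(C(C)C)C(C)C)c1 | intermediate
3 | 1-bromo-3-methylbut-2-ene (prenyl bromide) | CC(C)=CCBr | starting material
4 | [2,6-dimethoxy-4-(triisopropylsilyloxy)phenyl]lithium | [Li]c1c(OC)cc(O[Si](C(C)C)(C(C)C)C(C)C)cc1OC | intermediate
5 | [3,5-dimethoxy-4-(3-methylbut-2-en-1-yl)phenoxy]triisopropylsilane | COc1cc(O[Si](C(C)C)(C(C)C)C(C)C)cc(OC)c1CC=C(C)C | intermediate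
6 | lithium 3-methoxy-2-(3-methylbut-2-en-1-yl)-5-(triisopropylsilyloxy)phenolate | [Li]Oc1cc(O[Si](C(C)C)(C(C)C)C(C)C)cc(OC)c1CC=C(C)C | intermediate
7 | 3-methoxy-2-(3-methylbut-2-en-1-yl)-5-(triisopropylsilyloxy)phenol | COc1cc(O[Si](C(C)C)(C(C)C)C(C)C)cc(O)c1CC=C(C)C | intermediate
8 | tert-butyldimethyl(4-vinylphenoxy)silane | C=Cc1ccc(O[Si](C)(C)C(C)(C)C)cc1 | starting material
9 | allyl methyl carbonate | C=CCOC(=O)OC | starting material
10 | (E)-3-[4-(tert-butyldimethylsilyloxy)phenyl]prop-2-en-1-yl methyl carbonate | COC(=O)OC/C=C/c1ccc(O[Si](C)(C)C(C)(C)C)cc1 | intermediate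
11 | sodium 3-methoxy-2-(3-methylbut-2-en-1-yl)-5-(triisopropylsilyloxy)phenolate | [Na]Oc1cc(O[Si](C(C)C)(C(C)C)C(C)C)cc(OC)c1CC=C(C)C | intermediate
12 | (S)-tert-butyl(4-{1-[3-methoxy-2-(3-methylbut-2-en-1-yl)-5-(triisopropylsilyloxy)phenoxy]prop-2-en-1-yl}phenoxy)dimethylsilane | COc1cc(O[Si](C(C)C)(C(C)C)C(C)C)cc(c1CC=C(C)C)O[C@H](c1ccc(O[Si](C)(C)C(C)(C)C)cc1)C=C | intermediate
13 | 9-{(3S)-3-[4-(tert-butyldimethylsilyloxy)phenyl]-3-[3-methoxy-2-(3-methylbut-2-en-1-yl)-5-(triisopropylsilyloxy)phenoxy]propyl}-9-borabicyclo[3.3.1]nonane | COc1cc(O[Si](C(C)C)(C(C)C)C(C)C)cc(c1CC=C(C)C)O[C@H](c1ccc(O[Si](C)(C)C(C)(C)C)cc1)CCB1C2CCCC1CCC2 | intermediate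
14 | (3S)-3-[4-(tert-butyldimethylsilyloxy)phenyl]-3-[3-methoxy-2-(3-methylbut-2-en-1-yl)-5-(triisopropylsilyloxy)phenoxy]propan-1-ol | COc1cc(O[Si](C(C)C)(C(C)C)C(C)C)cc(c1CC=C(C)C)O[C@H](c1ccc(O[Si](C)(C)C(C)(C)C)cc1)CCO | intermediate
15 | (3S)-3-[4-(tert-butyldimethylsilyloxy)phenyl]-3-[3-methoxy-2-(3-methylbut-2-en-1-yl)-5-(triisopropylsilyloxy)phenoxy]propanal | COc1cc(O[Si](C(C)C)(C(C)C)C(C)C)cc(c1CC=C(C)C)O[C@H](c1ccc(O[Si](C)(C)C(C)(C)C)cc1)CC=O | intermediate
16 | chloro(methyl)aluminium (2S,4R)-2-[4-(tert-butyldimethylsilyloxy)phenyl]-7-methoxy-8-(3-methylbut-2-en-1-yl)-5-(triisopropylsilyloxy)chroman-4-olate | COc1cc(O[Si](C(C)C)(C(C)C)C(C)C)c2c(c1CC=C(C)C)O[C@H](c1ccc(O[Si](C)(C)C(C)(C)C)cc1)C[C@H]2O[Al](C)Cl | intermediate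
17 | (2S,4R)-2-[4-(tert-butyldimethylsilyloxy)phenyl]-7-methoxy-8-(3-methylbut-2-en-1-yl)-5-(triisopropylsilyloxy)chroman-4-ol | COc1cc(O[Si](C(C)C)(C(C)C)C(C)C)c2c(c1CC=C(C)C)O[C@H](c1ccc(O[Si](C)(C)C(C)(C)C)cc1)C[C@H]2O | intermediate
18 | (2S,4R)-2-(4-hydroxyphenyl)-7-methoxy-8-(3-methylbut-2-en-1-yl)chromane-4,5-diol | COc1cc(O)c2c(c1CC=C(C)C)O[C@H](c1ccc(O)cc1)C[C@H]2O | target

**Step count.** Total: 9 steps. Longest linear sequence: 8 steps (steps 1–3 and 5–9, from 3,5-dimethoxyphenol).

**Steps most likely to fail**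

1. Step 8 (key step). The aldehyde may be attacked on its other face, placing the C4–O bond pseudo-equatorial (2,4-cis series). The aluminium alkoxide may also ionise at the doubly ortho- and para-oxygenated benzylic C4 and lose the oxygen by elimination. The fallback sets out from aldehyde 15 and comes back at 17; it closes the same ring at the ketone oxidation level and corrects C4 afterwards. Pinnick oxidation of 15 (NaClO2, NaH2PO4, 2-methylbut-2-ene, t-BuOH/H2O) should give the (S)-3-aryloxy-3-arylpropanoic acid F1. Its mixed anhydride (TFAA, CH2Cl2, 0 °C) should undergo intramolecular Friedel–Crafts acylation at C4a to the (2S)-flavanone F2, a product that cannot ionise. NaBH4 (MeOH/THF, 0 °C) delivers hydride along the axial trajectory and should give the 2,4-cis alcohol F3 (2S,4S). Mitsunobu inversion (PhCO2H, PPh3, DIAD, THF, 0 °C) should give the 2,4-trans benzoate F4 (2S,4R). i-Bu2AlH (CH2Cl2, −78 °C) removes the benzoyl group and returns 17.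

2. Step 5. The hindered ortho-prenyl aryloxide may react sluggishly, so that the electron-rich branched ether isomerises to the linear ether or loses enantiomeric purity by reversible ionisation on the metal. The fallback sets out from styrene 8 and comes back at 14; it sets the C2 stereocentre by reagent-controlled allylboration and forms the C2–O1 bond by SN2 inversion. Ozonolysis of 8 (O3, CH2Cl2, −78 °C; Me2S) gives 4-(tert-butyldimethylsilyloxy)benzaldehyde F5. Allylboration with (+)-B-allyldiisopinocampheylborane (Et2O, −78 °C; NaBO3 work-up) should give the (R)-homoallylic alcohol F6. Ozonolysis with NaBH4 work-up gives the (R)-1,3-diol F7. Selective acylation of the primary hydroxyl (PivCl, pyridine, CH2Cl2, −20 °C) gives the pivalate F8. Mitsunobu etherification with phenol 7 (PPh3, DIAD, toluene, 0 °C) should proceed with inversion to the (S)-ether F9. i-Bu2AlH (CH2Cl2, −78 °C) removes the pivaloyl group and returns 14.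

3. Step 3. The phosphide may attack silicon and cleave the aryl silyl ether, after which the phenoxide-bearing ring no longer demethylates. The fallback sets out from prenyl bromide 3 and comes back at 7; it avoids demethylation altogether. C-Prenylation of commercial phloroglucinol with 3 (aqueous KOH, 0 °C to rt) gives 2-prenylphloroglucinol F10. Silylation of the unhindered hydroxyl para to the prenyl group (TIPSCl 1.0 equiv, imidazole, DMF, −20 °C) gives the symmetric resorcinol F11. Methylation of one of its two equivalent hydroxyls (MeI 1.0 equiv, K2CO3, acetone, rt, with recycling of unreacted F11) gives 7.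

**Further compounds**

F1 | step 8 | (3S)-3-[4-(tert-butyldimethylsilyloxy)phenyl]-3-[3-methoxy-2-(3-methylbut-2-en-1-yl)-5-(triisopropylsilyloxy)phenoxy]propanoic acid | COc1cc(O[Si](C(C)C)(C(C)C)C(C)C)cc(c1CC=C(C)C)O[C@H](c1ccc(O[Si](C)(C)C(C)(C)C)cc1)CC(=O)O
F2 | step 8 | (2S)-2-[4-(tert-butyldimethylsilyloxy)phenyl]-7-methoxy-8-(3-methylbut-2-en-1-yl)-5-(triisopropylsilyloxy)chroman-4-one | COc1cc(O[Si](C(C)C)(C(C)C)C(C)C)c2c(c1CC=C(C)C)O[C@H](c1ccc(O[Si](C)(C)C(C)(C)C)cc1)CC2=O
F3 | step 8 | (2S,4S)-2-[4-(tert-butyldimethylsilyloxy)phenyl]-7-methoxy-8-(3-methylbut-2-en-1-yl)-5-(triisopropylsilyloxy)chroman-4-ol | COc1cc(O[Si](C(C)C)(C(C)C)C(C)C)c2c(c1CC=C(C)C)O[C@H](c1ccc(O[Si](C)(C)C(C)(C)C)cc1)C[C@@H]2O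
F4 | step 8 | (2S,4R)-2-[4-(tert-butyldimethylsilyloxy)phenyl]-7-methoxy-8-(3-methylbut-2-en-1-yl)-5-(triisopropylsilyloxy)chroman-4-yl benzoate | COc1cc(O[Si](C(C)C)(C(C)C)C(C)C)c2c(c1CC=C(C)C)O[C@H](c1ccc(O[Si](C)(C)C(C)(C)C)cc1)C[C@H]2OC(=O)c1ccccc1
F5 | step 5 | 4-(tert-butyldimethylsilyloxy)benzaldehyde | O=Cc1ccc(O[Si](C)(C)C(C)(C)C)cc1
F6 | step 5 | (1R)-1-[4-(tert-butyldimethylsilyloxy)phenyl]but-3-en-1-ol | O[C@@H](c1ccc(O[Si](C)(C)C(C)(C)C)cc1)CC=C
F7 | step 5 | (1R)-1-[4-(tert-butyldimethylsilyloxy)phenyl]propane-1,3-diol | O[C@@H](c1ccc(O[Si](C)(C)C(C)(C)C)cc1)CCO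
F8 | step 5 | (3R)-3-[4-(tert-butyldimethylsilyloxy)phenyl]-3-hydroxypropyl 2,2-dimethylpropanoate | O[C@@H](c1ccc(O[Si](C)(C)C(C)(C)C)cc1)CCOC(=O)C(C)(C)C
F9 | step 5 | (3S)-3-[4-(tert-butyldimethylsilyloxy)phenyl]-3-[3-methoxy-2-(3-methylbut-2-en-1-yl)-5-(triisopropylsilyloxy)phenoxy]propyl 2,2-dimethylpropanoate | COc1cc(O[Si](C(C)C)(C(C)C)C(C)C)cc(c1CC=C(C)C)O[C@H](c1ccc(O[Si](C)(C)C(C)(C)C)cc1)CCOC(=O)C(C)(C)C
F10 | step 3 | 2-(3-methylbut-2-en-1-yl)benzene-1,3,5-triol | CC(C)=CCc1c(O)cc(O)cc1O
F11 | step 3 | 2-(3-methylbut-2-en-1-yl)-5-(triisopropylsilyloxy)benzene-1,3-diol | CC(C)=CCc1c(O)cc(O[Si](C(C)C)(C(C)C)C(C)C)cc1O
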